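The readings were computed from invented constants.

**Blind side.** Two columns of readings cannot balance the solid substrate: the runs show first product and other mono adduct, and the rest of the charge stays unseen. The reckoning below therefore serves other mono adduct and leaves the shares to the forecast.

in all of them: solid substrate 0.10 M
- south-west: partner 0.15 M; run made earlier
- north-west: partner 0.21 M; run made earlier
- south-east: partner 0.37 M; run made earlier
- eta: partner 0.120 M; time 3.0 min
- delta: partner 0.400 M; time 3.0 min

| run | time / s | other mono adduct / % | first product / % |
|---|---|---|---|
| south-west | 10.0 | 0.2 | 0.2 |
| south-west | 20.0 | 0.3 | 1.2 |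
| south-west | 40.0 | 2.1 | 3.2 |
| south-west | 60.0 | 3.3 | 5.0 |
| south-west | 120 | 9.3 | 8.4 |
| north-west | 12.0 | 0.5 | 0.7 |
| north-west | 30.0 | 1.6 | 2.2 |
| north-west | 60.0 | 4.4 | 4.4 |
| north-west | 90.0 | 8.5 | 6.5 |
| north-west | 120 | 12.0 | 8.0 |
| south-east | 25.0 | 1.8 | 2.4 |
| south-east | 50.0 | 5.5 | 4.4 |
| south-east | 80.0 | 9.8 | 5.0 |
| south-east | 90.0 | 11.3 | 5.6 |
| south-east | 120 | 15.9 | 6.5 |

(standard deviation of a reading: 0.3 percentage points)

- at the start none of the solid substrate is in solution
- a reading or a percentage of first product counts all its forms, free or not

- which of these holds the largest part of the solid substrate at the end of eta (bis adduct / solid substrate / other mono adduct / first product)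
- which of these holds the largest part of the solid substrate at the end of delta (bis adduct / solid substrate / other mono adduct / first product)
- how much other mono adduct is there at the end of eta, in percent of the solid substrate charged

**Turning partner.** Over each run's last readings, other mono adduct climbs 0.0600 /min of the charge in the south-west run and 0.0891 /min in the south-east run, less than in proportion to partner. My reckoning takes a hyperbola, slope = ceiling·[partner]/([partner]+K), and assumes dissolving as the rate-limiting step at the ceiling. These two runs give a ceiling of 0.133 /min and K of 0.183 M. The north-west run, left out, reads 0.0760 /min against 0.0712 /min from the hyperbola. For eta, the hyperbola gives 0.0527 /min, the late slope of other mono adduct, which is carried on.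

**Turning time.** Integrating a constant slope gives slope·(t − lag), and the south-west run gives a lag of 0.450 min. From the south-west run at 2 min, changing partner alone to that of eta gives 8.17 %, and changing time alone to 3.0 min gives 15.3 %. Both changes give 13.5 % for eta, and the same reckoning gives 23.3 % for delta.

**The forecast.** It says “Most therefore remains as solid substrate in both eta and delta.” It puts other mono adduct in eta at 14.5 %, between 12 % and 17 %, higher than my figure.

**The result.** Of the four asked, solid substrate leads eta at 30.9 %, as forecast. Against the forecast, bis adduct leads delta at 46.1 %.

    starting material + partner → first product (k = 0.0650 /M/s)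
    starting material + partner → other mono adduct (k = 0.0340 /M/s)
    partner + first product → bis adduct (k = 0.190 /M/s)
    partner + other mono adduct → bis adduct (k = 0.00220 /M/s)
    starting material + first product ⇌ idle adduct, settled at all times (K = 12.0 /M)
    solid substrate ⇌ starting material, rate k6*(cs6 - [starting material]) while solid is left; crystals form when [starting material] > cs6 (solubility = 46.0 mM, k = 0.0160 /s)
    crystals ⇌ first product, rate k7*(cs7 - [first product]) while solid is left; crystals form when [first product] > cs7 (solubility = 0.0570 M, k = 1.30 /s)

**Slope tested.** Eta holds 12.4 % other mono adduct and delta 25.2 %, while the south-west run at its last reading gives 7.97 % with partner alone changed to that of eta and 14.5 % with time alone changed. Read at 5.0 min, eta holds 19.1 %, where the same slope gives 24.0 %, and its partner is down to 32 % of the charge.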